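**Plan**
- Retrosynthesis: the two formyl C–C bonds and the exocyclic C=CH2 (back to C=O) are cut first; then both cyclobutane bonds (β-carbon–CMe2 and α-carbon–CH2) are cut to isobutylene and a chroman-fused (Z)-cyclonon-2-enone; then the ring C=C (metathesis), the C2–allyl, C2–methyl and C3–CH2 bonds back to a 4-phenyldihydrocoumarin, and the C4–phenyl bond back to 5,7-dimethoxycoumarin.
- Enabling feature: the gem-dimethylcyclobutane shares with the nine-membered carbocycle the two ring carbons next to the methylene-bearing carbon (the nearer one carries the cyclobutane CH2, the farther one the CMe2). Once that carbon is a ketone, the shared bond is the C=C of a cyclononenone and the CH2–CMe2 unit is isobutylene.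
- Forward order of rings: chroman (opened from the coumarin lactone, reclosed in the oxocarbenium allylation), then the nine-membered ring (ring-closing metathesis), then the cyclobutane (photocycloaddition); demethylation, methylenation and diformylation follow.
- Stereochemistry: C4 from the chiral rhodium catalyst; C3 trans to phenyl in the enolate Michael addition; C2 by anti attack of allylsilane on the cyclic oxocarbenium ion; the cyclobutane β-carbon by substrate-controlled approach of isobutylene; the α-carbon by base equilibration to the trans ring fusion.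

Key step: step 13

Assumption: (R)-SEGPHOS is taken to deliver the (R)-lactone 3, as it does with simpler coumarins; should the sense be opposite, the (S)-ligand would be used.

**Step 1**
Reactants: 1 5,7-dimethoxycoumarin; 2 phenylboronic acid
Product: 3 (R)-5,7-dimethoxy-4-phenylchroman-2-one
Conditions: Rh(acac)(C2H4)2 (3 mol %), (R)-SEGPHOS (3.3 mol %), 2 (5 equiv), dioxane/H2O 10:1, 60 °C
Reagents that add atoms: none
Why: Rhodium-catalysed asymmetric 1,4-addition of the arylboronic acid (Hayashi–Miyaura reaction) to the coumarin C3=C4 bond, in which the bisphosphine-bound phenylrhodium species selects one enantioface and sets C4 as R before water protonates the rhodium enolate.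

**Step 2**
Reactants: 3 (R)-5,7-dimethoxy-4-phenylchroman-2-one
Product: 5 tert-butyl 3-[(3S,4R)-5,7-dimethoxy-2-oxo-4-phenylchroman-3-yl]propanoate, via lithium enolate 4 (not isolated)
Conditions: LiN(SiMe3)2 (1.05 equiv), THF, −78 °C; tert-butyl acrylate (1.0 equiv), −78 °C; aq. NH4Cl at −78 °C
Reagents that add atoms: tert-butyl acrylate C=CC(=O)OC(C)(C)C
Why: Michael addition of the lactone lithium enolate to the acrylate, in which the pseudoaxial 4-phenyl group shields one enolate face so that the new chain enters trans to it and sets C3 as S.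

**Step 3**
Reactants: 5 tert-butyl 3-[(3S,4R)-5,7-dimethoxy-2-oxo-4-phenylchroman-3-yl]propanoate
Product: 6 tert-butyl (4S)-4-[(R)-(2-hydroxy-4,6-dimethoxyphenyl)(phenyl)methyl]-5-[methoxy(methyl)amino]-5-oxopentanoate
Conditions: AlMe3 (3 equiv), MeNHOMe·HCl (3 equiv), CH2Cl2, 0 → 23 °C; cold aq. potassium sodium tartrate; used without storage
Reagents that add atoms: N,O-dimethylhydroxylamine hydrochloride CNOC.Cl
Why: Weinreb aminolysis of the lactone by the aluminium amide, which should open only the aryl ester because it is far more electrophilic than the hindered tert-butyl ester, and which touches neither stereocentre.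

**Step 4**
Reactants: 6 tert-butyl (4S)-4-[(R)-(2-hydroxy-4,6-dimethoxyphenyl)(phenyl)methyl]-5-[methoxy(methyl)amino]-5-oxopentanoate
Product: 7 tert-butyl (4S)-4-[(R)-(2-hydroxy-4,6-dimethoxyphenyl)(phenyl)methyl]-5-oxohexanoate
Conditions: MeMgBr (3 equiv), THF, −20 → 0 °C; aq. NH4Cl
Reagents that add atoms: methylmagnesium bromide C[Mg]Br
Why: Grignard addition to the Weinreb amide should stop at the ketone through the magnesium chelate (one equivalent is spent on the phenol), while the tert-butyl ester is inert at this temperature.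

**Step 5**
Reactants: 7 tert-butyl (4S)-4-[(R)-(2-hydroxy-4,6-dimethoxyphenyl)(phenyl)methyl]-5-oxohexanoate
Product: 8 tert-butyl 3-[(2R,3S,4R)-2-allyl-5,7-dimethoxy-2-methyl-4-phenylchroman-3-yl]propanoate
Conditions: allyltrimethylsilane (4 equiv), BF3·OEt2 (2 equiv), CH2Cl2, −78 → −40 °C
Reagents that add atoms: allyltrimethylsilane C=CC[Si](C)(C)C
Why: Hosomi–Sakurai allylation of the 2-methylchromenylium (cyclic oxocarbenium) ion that the keto-phenol forms with the Lewis acid; A(1,2) strain to the C2 methyl and peri strain to the 5-methoxy group hold the C3 chain and the 4-phenyl group pseudoaxial, so the silane should attack C2 anti to the adjacent C3 chain and set the quaternary centre as 2R (allyl trans to the C3 chain, methyl cis to it).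

**Step 6**
Reactants: 8 tert-butyl 3-[(2R,3S,4R)-2-allyl-5,7-dimethoxy-2-methyl-4-phenylchroman-3-yl]propanoate
Product: 10 tert-butyl 3-[(2R,3S,4R)-2-(3-hydroxypropyl)-5,7-dimethoxy-2-methyl-4-phenylchroman-3-yl]propanoate, via B-alkyl-9-BBN adduct 9 (not isolated)
Conditions: 9-BBN (1.5 equiv), THF, 0 → 23 °C; then 30 % H2O2, 3 M NaOH, 0 °C
Reagents that add atoms: hydrogen peroxide OO
Why: Brown hydroboration–oxidation places the hydroxyl on the terminal carbon of the only alkene, and the tert-butyl ester tolerates the borane and the brief cold alkaline oxidation.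

**Step 7**
Reactants: 10 tert-butyl 3-[(2R,3S,4R)-2-(3-hydroxypropyl)-5,7-dimethoxy-2-methyl-4-phenylchroman-3-yl]propanoate
Product: 11 tert-butyl 3-[(2R,3S,4R)-5,7-dimethoxy-2-methyl-2-(3-oxopropyl)-4-phenylchroman-3-yl]propanoate
Conditions: Dess–Martin periodinane (1.3 equiv), NaHCO3, CH2Cl2, 0 → 23 °C
Reagents that add atoms: none
Why: Dess–Martin oxidation of the primary alcohol to the aldehyde under buffered conditions that leave the electron-rich arene and the ester alone.

**Step 8**
Reactants: 11 tert-butyl 3-[(2R,3S,4R)-5,7-dimethoxy-2-methyl-2-(3-oxopropyl)-4-phenylchroman-3-yl]propanoate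
Product: 12 tert-butyl 3-[(2R,3S,4R)-2-(but-3-en-1-yl)-5,7-dimethoxy-2-methyl-4-phenylchroman-3-yl]propanoate
Conditions: Ph3PCH3Br (1.5 equiv), KOtBu (1.4 equiv), THF, 0 °C
Reagents that add atoms: methyltriphenylphosphonium bromide C[P+](c1ccccc1)(c1ccccc1)c1ccccc1.[Br-]
Why: Wittig methylenation of the aldehyde by the non-stabilised ylide, which does not attack the tert-butyl ester at 0 °C.

**Step 9**
Reactants: 12 tert-butyl 3-[(2R,3S,4R)-2-(but-3-en-1-yl)-5,7-dimethoxy-2-methyl-4-phenylchroman-3-yl]propanoate
Product: 13 3-[(2R,3S,4R)-2-(but-3-en-1-yl)-5,7-dimethoxy-2-methyl-4-phenylchroman-3-yl]propanal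
Conditions: iBu2AlH (1.15 equiv), CH2Cl2, −78 °C; MeOH, then aq. potassium sodium tartrate
Reagents that add atoms: none
Why: Partial reduction of the tert-butyl ester, whose tetrahedral aluminium hemiacetal should persist at −78 °C and release the aldehyde only on work-up.

**Step 10**
Reactants: 13 3-[(2R,3S,4R)-2-(but-3-en-1-yl)-5,7-dimethoxy-2-methyl-4-phenylchroman-3-yl]propanal
Product: 14 5-[(2R,3S,4R)-2-(but-3-en-1-yl)-5,7-dimethoxy-2-methyl-4-phenylchroman-3-yl]pent-1-en-3-ol (carbinol epimers)
Conditions: CH2=CHMgBr (1.5 equiv), THF, −78 → 0 °C; aq. NH4Cl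
Reagents that add atoms: vinylmagnesium bromide C=C[Mg]Br
Why: Grignard 1,2-addition to the aldehyde; the new carbinol centre is not controlled and need not be, because step 12 oxidises it.

**Step 11**
Reactants: 14 5-[(2R,3S,4R)-2-(but-3-en-1-yl)-5,7-dimethoxy-2-methyl-4-phenylchroman-3-yl]pent-1-en-3-ol (carbinol epimers)
Product: 15 chroman-fused (Z)-cyclonon-2-en-1-ol (5,7-dimethyl ether; carbinol epimers)
Conditions: second-generation Grubbs catalyst (H2IMes)(PCy3)Cl2Ru=CHPh (10 mol %), 1,4-benzoquinone (20 mol %), toluene (1 mM), 80 °C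
Reagents that add atoms: none
Why: Ring-closing metathesis of the two terminal alkenes, helped by the gauche disposition of the trans-vicinal chains on the chroman and driven by loss of ethylene; the nine-membered ring should admit only the (Z)-alkene.

**Step 12**
Reactants: 15 chroman-fused (Z)-cyclonon-2-en-1-ol (5,7-dimethyl ether; carbinol epimers)
Product: 16 chroman-fused (Z)-cyclonon-2-enone (5,7-dimethyl ether)
Conditions: Dess–Martin periodinane (1.3 equiv), NaHCO3, CH2Cl2, 0 °C; used at once
Reagents that add atoms: none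
Why: Dess–Martin oxidation converges both allylic carbinol epimers on one enone under neutral buffered conditions, which should avoid base-induced drift of the double bond out of conjugation.

**Step 13**
Reactants: 16 chroman-fused (Z)-cyclonon-2-enone (5,7-dimethyl ether); 17 isobutylene
Product: 19 trans-fused gem-dimethylcyclobutane ketone (5,7-dimethyl ether), via cis-fused epimer 18 (not isolated)
Conditions: hν (366 nm), isobutylene/CH2Cl2 1:1, −78 °C; evaporation; then NaOMe (0.2 equiv), MeOH, 23 °C
Reagents that add atoms: none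
Why: Proposed new method: the closest known reaction type is the enone–alkene [2+2] photocycloaddition of small-ring enones with isobutylene, which has not been shown on a nine-membered (Z)-enone because its triplet normally relaxes by twisting to the E isomer; here only the n→π* band is excited, and the twisted triplet, reached from the Z and the E form alike so that isomerisation merely recycles material, is meant to be trapped by isobutylene used as co-solvent at −78 °C. The triplet should bond through its α-carbon to the CH2 terminus of isobutylene to give a triplet 1,4-diradical (secondary at the β-carbon, tertiary at CMe2), and after spin inversion radical recombination between the β-carbon and CMe2 closes the four-membered ring. This head-to-tail orientation is the one normally found for electron-rich alkenes with cyclic enones. The β-carbon stereocentre is set by approach of the alkene to the outer face of the folded nine-membered ring trans-fused to the chroman (substrate control that is expected but not assured), and the α-carbon stereocentre is set afterwards by methoxide equilibration through the enolate to the trans ring fusion, the more stable arrangement of bicyclo[7.2.0]undecan-2-ones. The step therefore needs regioselectivity and face selectivity at the β-carbon only, and the alkoxyarene and the phenyl ring do not absorb at this wavelength.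

**Step 14**
Reactants: 19 trans-fused gem-dimethylcyclobutane ketone (5,7-dimethyl ether)
Product: 20 trans-fused cyclobutane ketone 5,7-diphenol
Conditions: BBr3 (5 equiv), CH2Cl2, −78 → 0 °C; MeOH, aq. NaHCO3
Reagents that add atoms: none
Why: Boron tribromide O-demethylation of both aryl methyl ethers (bromide attacks the methyl of the boron-complexed ether), placed at the ketone stage before any alkene is present; the tertiary chroman ether should survive at low temperature as it does in other 2,2-dialkylchromans.

**Step 15**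
Reactants: 20 trans-fused cyclobutane ketone 5,7-diphenol
Product: 21 exocyclic methylene 5,7-diphenol
Conditions: Ph3PCH3Br (6 equiv), KOtBu (6 equiv), THF, 0 → 60 °C; aq. NH4Cl
Reagents that add atoms: methyltriphenylphosphonium bromide C[P+](c1ccccc1)(c1ccccc1)c1ccccc1.[Br-]
Why: Wittig methylenation of the ring ketone with excess ylide to cover the two phenoxides; the α ring-fusion centre is already the thermodynamic epimer and cannot be lost to the basic medium.

**Step 16**
Reactants: 21 exocyclic methylene 5,7-diphenol
Product: 23 CNP0253700.4 (6,8-diformyl-5,7-dihydroxy target), via bis(iminium) salt 22 (not isolated)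
Conditions: POCl3 (6 equiv), DMF (10 equiv), EtOAc, 0 → 23 °C; then aq. NaOAc, 40 °C
Reagents that add atoms: N,N-dimethylformamide CN(C)C=O; water O
Why: Vilsmeier–Haack double formylation in which the chloroiminium ion attacks C6 and C8, the only free positions of the phloroglucinol-type ring and each ortho or para to three oxygens, far faster than it attacks the 1,1-disubstituted alkene; buffered hydrolysis then releases both aldehydes.

**Compound list**
1 | 5,7-dimethoxycoumarin | COc1cc(OC)c2ccc(=O)oc2c1 | starting material
2 | phenylboronic acid | OB(O)c1ccccc1 | starting material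
3 | (R)-5,7-dimethoxy-4-phenylchroman-2-one | O=C1C[C@H](c2ccccc2)c2c(OC)cc(OC)cc2O1 | intermediate
4 | lithium enolate of 3 (not isolated) | [Li+].[O-]C1=C[C@H](c2ccccc2)c2c(OC)cc(OC)cc2O1 | intermediate
5 | tert-butyl 3-[(3S,4R)-5,7-dimethoxy-2-oxo-4-phenylchroman-3-yl]propanoate (3,4-trans) | O=C1Oc2cc(OC)cc(OC)c2[C@@H](c2ccccc2)[C@@H]1CCC(=O)OC(C)(C)C | intermediate
6 | tert-butyl (4S)-4-[(R)-(2-hydroxy-4,6-dimethoxyphenyl)(phenyl)methyl]-5-[methoxy(methyl)amino]-5-oxopentanoate (Weinreb amide phenol) | CON(C)C(=O)[C@@H](CCC(=O)OC(C)(C)C)[C@H](c1ccccc1)c1c(O)cc(OC)cc1OC | intermediate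
7 | tert-butyl (4S)-4-[(R)-(2-hydroxy-4,6-dimethoxyphenyl)(phenyl)methyl]-5-oxohexanoate (methyl ketone phenol, in equilibrium with its cyclic hemiketal) | CC(=O)[C@@H](CCC(=O)OC(C)(C)C)[C@H](c1ccccc1)c1c(O)cc(OC)cc1OC | intermediate
8 | tert-butyl 3-[(2R,3S,4R)-2-allyl-5,7-dimethoxy-2-methyl-4-phenylchroman-3-yl]propanoate (allyl trans to the C3 chain and cis to phenyl) | C=CC[C@@]1(C)Oc2cc(OC)cc(OC)c2[C@@H](c2ccccc2)[C@@H]1CCC(=O)OC(C)(C)C | intermediate
9 | B-alkyl-9-borabicyclo[3.3.1]nonane adduct of 8, boron on the terminal carbon (not isolated) | C1CCC2CCCC1B2CCC[C@@]3(C)Oc4cc(OC)cc(OC)c4[C@@H](c4ccccc4)[C@@H]3CCC(=O)OC(C)(C)C | intermediate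
10 | tert-butyl 3-[(2R,3S,4R)-2-(3-hydroxypropyl)-5,7-dimethoxy-2-methyl-4-phenylchroman-3-yl]propanoate | OCCC[C@@]1(C)Oc2cc(OC)cc(OC)c2[C@@H](c2ccccc2)[C@@H]1CCC(=O)OC(C)(C)C | intermediate
11 | tert-butyl 3-[(2R,3S,4R)-5,7-dimethoxy-2-methyl-2-(3-oxopropyl)-4-phenylchroman-3-yl]propanoate | O=CCC[C@@]1(C)Oc2cc(OC)cc(OC)c2[C@@H](c2ccccc2)[C@@H]1CCC(=O)OC(C)(C)C | intermediate
12 | tert-butyl 3-[(2R,3S,4R)-2-(but-3-en-1-yl)-5,7-dimethoxy-2-methyl-4-phenylchroman-3-yl]propanoate | C=CCC[C@@]1(C)Oc2cc(OC)cc(OC)c2[C@@H](c2ccccc2)[C@@H]1CCC(=O)OC(C)(C)C | intermediate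
13 | 3-[(2R,3S,4R)-2-(but-3-en-1-yl)-5,7-dimethoxy-2-methyl-4-phenylchroman-3-yl]propanal | C=CCC[C@@]1(C)Oc2cc(OC)cc(OC)c2[C@@H](c2ccccc2)[C@@H]1CCC=O | intermediate
14 | 5-[(2R,3S,4R)-2-(but-3-en-1-yl)-5,7-dimethoxy-2-methyl-4-phenylchroman-3-yl]pent-1-en-3-ol (both carbinol epimers) | C=CCC[C@@]1(C)Oc2cc(OC)cc(OC)c2[C@@H](c2ccccc2)[C@@H]1CCC(O)C=C | intermediate
15 | chroman-fused (Z)-cyclonon-2-en-1-ol: nine-membered carbocycle trans-fused at chroman C2–C3, CH(OH) three carbons from chroman C3, (Z)-CH=CH next to it; 5,7-dimethyl ether; both carbinol epimers | OC1/C=C\CC[C@@]2(C)Oc3cc(OC)cc(OC)c3[C@@H](c3ccccc3)[C@@H]2CC1 | intermediate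
16 | chroman-fused (Z)-cyclonon-2-enone (5,7-dimethyl ether) | O=C1/C=C\CC[C@@]2(C)Oc3cc(OC)cc(OC)c3[C@@H](c3ccccc3)[C@@H]2CC1 | intermediate
17 | isobutylene | C=C(C)C | starting material
18 | cis-fused cyclobutane ketone, the α-epimer of 19 (not isolated) | O=C1CC[C@H]2[C@H](c3ccccc3)c3c(OC)cc(OC)cc3O[C@]2(C)CC[C@@H]2[C@H]1CC2(C)C | intermediate
19 | trans-fused gem-dimethylcyclobutane ketone (5,7-dimethyl ether): CMe2 on the β-carbon, CH2 on the α-carbon, ring-fusion hydrogens trans | O=C1CC[C@H]2[C@H](c3ccccc3)c3c(OC)cc(OC)cc3O[C@]2(C)CC[C@@H]2[C@@H]1CC2(C)C | intermediate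
20 | trans-fused cyclobutane ketone 5,7-diphenol | O=C1CC[C@H]2[C@H](c3ccccc3)c3c(O)cc(O)cc3O[C@]2(C)CC[C@@H]2[C@@H]1CC2(C)C | intermediate
21 | exocyclic methylene 5,7-diphenol (C6 and C8 unsubstituted) | C=C1CC[C@H]2[C@H](c3ccccc3)c3c(O)cc(O)cc3O[C@]2(C)CC[C@@H]2[C@@H]1CC2(C)C | intermediate
22 | 6,8-bis(dimethyliminiomethyl) dichloride of 21 (not isolated) | C=C1CC[C@H]2[C@H](c3ccccc3)c3c(O)c(C=[N+](C)C)c(O)c(C=[N+](C)C)c3O[C@]2(C)CC[C@@H]2[C@@H]1CC2(C)C.[Cl-].[Cl-] | intermediate
23 | CNP0253700.4 | C=C1CC[C@H]2[C@H](c3ccccc3)c3c(O)c(C=O)c(O)c(C=O)c3O[C@]2(C)CC[C@@H]2[C@@H]1CC2(C)C | target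

**Step count and risks**
Total steps: 16. Longest linear sequence: 16 steps (1 → 23).

Most likely to fail:

1. Step 13. The excited enone may decay by twisting and Z/E isomerisation faster than isobutylene captures it, the double bond may drift out of conjugation under irradiation, or addition may occur head-to-head or on the wrong face of the β-carbon. The fallback builds the same cyclobutane by known polar chemistry and sets out from 16. A Mukaiyama–Michael addition of 1-methoxy-2-methyl-1-(trimethylsilyloxy)propene (TiCl4, CH2Cl2, −78 °C) puts the CMe2CO2Me unit on the β-carbon and gives the Mukaiyama–Michael keto ester F1. LiAlH4 reduces ketone and ester to the diol F2. TsCl in pyridine sulfonylates the primary neopentyl hydroxyl to the primary monotosylate F3. Dess–Martin oxidation restores the ring ketone in the keto tosylate F4. KOtBu in t-BuOH/THF then closes the four-membered ring by intramolecular alkylation of the enolate at the α-methine and equilibrates the ring fusion to trans, which rejoins the route at 19.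

2. Step 11. Cross-metathesis oligomerisation may outrun closure of the strained nine-membered ring, or ruthenium hydride may isomerise the allylic alcohol. The fallback forms the ring by carbonyl addition instead and sets out from 11. Stork–Zhao olefination (Ph3PCH2I iodide, NaN(SiMe3)2, THF, −78 °C) gives the (Z)-vinyl iodide ester F5. iBu2AlH at −78 °C reduces the tert-butyl ester to the (Z)-iodo aldehyde F6. Intramolecular Nozaki–Hiyama–Kishi coupling (CrCl2, catalytic NiCl2, DMSO, high dilution) joins the iodine-bearing vinyl carbon to the aldehyde carbon and returns to the route at 15.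

3. Step 5. Facial selectivity at C2 may be poor or reversed if the silane avoids the pseudoaxial phenyl group and attacks syn to the C3 chain, and the C3 configuration may erode through the enol ether of the oxocarbenium ion. The fallback exchanges the roles of the two C2 substituents and sets out from 6. But-3-enylmagnesium bromide gives the butenyl ketone phenol F7. Trimethyl orthoformate with pyridinium p-toluenesulfonate in MeOH closes it to the cyclic methyl ketal F8. AlMe3 in CH2Cl2 (−78 → 0 °C) ionises the ketal and delivers methyl to the oxocarbenium face that the allylsilane preferred, which now places methyl cis to the C3 chain. This comes back to the route at 12 and makes steps 5 to 8 unnecessary.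

**Further compounds**
F1 | step 13 | Mukaiyama–Michael keto ester (methyl 2-methylpropanoate unit on the β-carbon of the nine-membered ketone) | O=C1CC[C@H]2[C@H](c3ccccc3)c3c(OC)cc(OC)cc3O[C@]2(C)CC[C@@H](C(C)(C)C(=O)OC)C1
F2 | step 13 | diol (ring carbinol epimers; primary neopentyl alcohol) | OC1CC[C@H]2[C@H](c3ccccc3)c3c(OC)cc(OC)cc3O[C@]2(C)CC[C@@H](C(C)(C)CO)C1
F3 | step 13 | primary monotosylate | OC1CC[C@H]2[C@H](c3ccccc3)c3c(OC)cc(OC)cc3O[C@]2(C)CC[C@@H](C(C)(C)COS(=O)(=O)c3ccc(C)cc3)C1
F4 | step 13 | keto tosylate | O=C1CC[C@H]2[C@H](c3ccccc3)c3c(OC)cc(OC)cc3O[C@]2(C)CC[C@@H](C(C)(C)COS(=O)(=O)c3ccc(C)cc3)C1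
F5 | step 11 | (Z)-vinyl iodide ester | I/C=C\CC[C@@]1(C)Oc2cc(OC)cc(OC)c2[C@@H](c2ccccc2)[C@@H]1CCC(=O)OC(C)(C)C
F6 | step 11 | (Z)-iodo aldehyde | I/C=C\CC[C@@]1(C)Oc2cc(OC)cc(OC)c2[C@@H](c2ccccc2)[C@@H]1CCC=O
F7 | step 5 | butenyl ketone phenol | C=CCCC(=O)[C@@H](CCC(=O)OC(C)(C)C)[C@H](c1ccccc1)c1c(O)cc(OC)cc1OC
F8 | step 5 | cyclic methyl ketal (2-butenyl-2-methoxychroman, both anomers) | C=CCCC1(OC)Oc2cc(OC)cc(OC)c2[C@@H](c2ccccc2)[C@@H]1CCC(=O)OC(C)(C)C
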